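**Remarks and assumptions**
- Halimane numbering is used for every bicyclic compound and, by extension, for the polyene 3, whose olefins are then C3=C4, C5=C10, C8=C9 and C13=C14. α/β refer to the usual drawing (ring A left, ring B right, C10 at the top junction).
- Diphosphates 3 and 4 are handled as ammonium salts and written as the free acids.
- Finding the cyclase variant by mutagenesis and screening is counted as part of step 3.

## The problem

The target is a syn-halimane. Rings A and B are six-membered carbocycles that share the tetrasubstituted C5=C10 olefin; ring A carries the C4 gem-dimethyl group and ring B four contiguous stereocentres: C6 (β-hydroxyl), C7 (β-acetoxy), C8 (α-methyl, C17) and the quaternary C9 (β-methyl C20 and the α-oriented C11–C16 chain). The chain ends in a fifth stereocentre, the tertiary vinyl carbinol C13, four bonds away from C9. The C8/C9 pair has no functional group beside it and must be made together with the skeleton. Once it exists, the C8 methyl can direct an oxygen onto C7 and the C7 substituent can direct hydride onto C6, whereas C13 is too remote for relay and needs reagent control. Three functions are fragile: the tertiary allylic alcohol at C13 (ionisation, 1,3-transposition under acid or hexavalent chromium), the allylic C6 alcohol beside the tetrasubstituted olefin (ionisation) and the cis hydroxy acetate (acyl shift under base), so the last steps must be cold and near neutral. A further difficulty is that the C5=C10 olefin has two allylic methylenes, C1 and C6, in almost the same environment. What makes a short route possible is that the twenty carbons are a geranylgeranyl chain folded once: C4–C5 and C9–C10 are the bonds of a proton-initiated bicyclisation, C20 on C9 and the hydrogen on C8 sit where a 1,2-methyl and a 1,2-hydride shift would leave them, the C5=C10 olefin is what loss of the C5 proton gives, and C13–C15 is the untouched allylic terminus of the polyene.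

## Retrosynthesis

**C6–H bond (14 from 13).** The C6 carbinol is traced back to the ketone of 13. Cutting the acetate first would leave a diol whose two secondary hydroxyls must then be told apart. With the acetate in place the C7 substituent is the bulky neighbour that sends hydride to the α face. 13 has one stereocentre fewer. The forward step must be a 1,2-reduction from the α face without acyl shift.

**C7–O bond (13 from 12 from 10, through enolate 11).** The C7 oxygen is removed, then the acetyl group. C7 is the α′ position of the C6 ketone and lies next to the C8 methyl, which can steer the oxidant. The neighbouring option, cis-dihydroxylation of a C6=C7 olefin, would need a ring-B diene and would compete with the vinyl group. 10 keeps only C8, C9 and C13 as stereocentres. The forward step needs kinetic deprotonation at C7, not at C1, and attack anti to the C8 methyl.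

**C6=O bond (10 from 8, through peroxide 9).** The carbonyl oxygen is removed to give the hydrocarbon ring system of 8. Allylic C–H oxidation is the only way to bring oxygen into ring B without new carbon–carbon bonds. It is placed after the side chain is finished because the vinyl carbinol of 8 has no allylic hydrogen, whereas the trisubstituted chain olefin of 5 would be attacked. The forward step must spare the tertiary allylic alcohol and must choose C6 over C1 as far as it can; this is the weakest selectivity of the route and is treated under the risks.

**C13 carbinol (8 from 7 from 6 from 5).** The vinyl carbinol is the 1,3-transposed form of the primary allylic alcohol 5, reached through the 2,3-epoxy alcohol 6 and its iodide 7. No carbon–carbon bond is cut. Vinyl addition to a C13 methyl ketone would give no control at this remote centre; the Sharpless epoxidation sets it by reagent control (ligand antipode under step 5) and the reductive opening keeps the C13–O bond. 5 has no oxygen stereocentre and is the dephosphorylated product of the key step.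

**C4–C5, C9–C10 and C9–C20 bonds (5 from 4 from 3).** Both rings are opened, C20 is returned from C9 to C10 and hydrogen from C8 to C9, which leads to the achiral polyene 3. Stepwise construction of the C8/C9 pair would be long, and acid treatment of the free polyene gives the anti fold, water capture and olefin mixtures. The cut removes two rings, three skeletal bonds and two stereocentres at once. The forward reaction must hold the syn (chair–boat) fold, allow both shifts and end by loss of the C5 proton.

**C15–O–P bond (3 from 2 from 1).** The diphosphate is made by displacement of the allylic chloride 2, which comes from commercial geranylgeraniol 1.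

## Roads not taken

**Alternative 1:** The C6–O and C7–O bonds are cut back to an arene edge. A Rieske arene dioxygenase would add dioxygen across the only free edge of the tetralin A1 to give the cis-dihydrodiol A2.
- Merits: both carbinol centres and their cis relation arise in one step and as one enantiomer, and there is no C1/C6 ambiguity because A1 has a single unsubstituted edge. In this respect it is better than the chosen plan.
- Weak points: in A2 the carbons C8 and C9 are still sp2 and fully substituted, so the tertiary C8 and the quaternary C9 with its methyl group would have to be built afterwards on a hindered diene that dehydrates easily to a phenol. Acceptance of a tetrasubstituted arene with a peri quaternary carbon is itself unproven. The whole C12–C16 chain with C13 is still missing.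
- Comparison: the chosen plan sets against the cleaner diol the fact that its key step makes exactly the part Alternative 1 leaves open: C8, C9, C20 and the full chain.

**Alternative 2:** The C5–C6 bond is cut. The acid chloride A3, activated by SnCl4, would be attacked by C5 of the ring-A olefin (6-endo closure of ring B), and loss of the C5 proton from the C10 cation would give the enone A4.
- Merits: the C6 carbonyl is placed by carbon–carbon bond formation, so oxidation at C1 cannot occur, and A4 is the counterpart of enone 10 made by classical chemistry only. On regiocontrol at C6 and on precedent it is better than the chosen plan.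
- Weak points: the difficulty moves into A3, whose acyclic C8/C9 pair (a tertiary centre next to a quaternary one bearing a cyclohexenyl group) must be made first. Cationic acylation of trisubstituted olefins also gives β-chloro ketones and olefin isomers. The chain must later be grown from the neopentyl C11 and C13 set separately.
- Comparison: the chosen plan sets against this a skeleton with the native chain in three steps from a commercial alcohol.

**Alternative 3:** The C8–C9 bond is cut. The bicyclic lactone A5 would be converted into its silyl ketene acetal A6, whose [3,3] shift (Ireland–Claisen ring contraction) would form C8–C9 and give the diene acid A7.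
- Merits: C8 and the quaternary C9 come from one carbinol centre by chirality transfer, and the C6=C7 olefin of A7 is ready for cis-dihydroxylation, again without a C1/C6 problem.
- Weak points: the ring forces a boat transition state, so the C8 configuration rests on one geometry. A6 is a silyloxy-2H-pyran that can open electrocyclically. The C11 carboxyl is neopentyl, so five chain carbons including C13 must be added at a hindered centre, and A5 must first be made as one enantiomer.
- Comparison: it is better on the diol; the chosen plan is shorter and delivers the chain with its C13 handle in the key step.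

Key step: step 3

## Route

Step 1
Reactants: 1 (2E,6E,10E)-geranylgeraniol
Product: 2 (2E,6E,10E)-geranylgeranyl chloride
Conditions: NCS, Me2S, CH2Cl2, −30 to 0 °C
Reagents that add atoms: N-chlorosuccinimide, O=C1CCC(=O)N1Cl
Why: Corey–Kim chlorination of a primary allylic alcohol; chloride displaces the sulfonium-activated oxygen at the carbinol carbon (SN2) without allylic transposition or loss of the (E)-geometry.

Step 2
Reactants: 2 (2E,6E,10E)-geranylgeranyl chloride
Product: 3 (2E,6E,10E)-geranylgeranyl diphosphate (tris-ammonium salt, written as the free acid)
Conditions: (n-Bu4N)3HP2O7, MeCN, 25 °C; cation exchange (NH4+ form), NH4HCO3 buffer; cellulose chromatography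
Reagents that add atoms: tris(tetrabutylammonium) hydrogen diphosphate, CCCC[N+](CCCC)(CCCC)CCCC.CCCC[N+](CCCC)(CCCC)CCCC.CCCC[N+](CCCC)(CCCC)CCCC.OP(=O)([O-])OP(=O)([O-])[O-]
Why: SN2 displacement of a primary allylic chloride by diphosphate, the standard entry to allylic diphosphates; the olefin geometry is untouched.

Step 3
Reactants: 3 (2E,6E,10E)-geranylgeranyl diphosphate
Product: 4 syn-halima-5(10),13E-dien-15-yl diphosphate (8R,9R; 8α-methyl, 9β-methyl, 9α-chain)
Conditions: purified variant of syn-copalyl diphosphate synthase (class 2 diterpene cyclase; catalytic-base histidine exchanged, residues around C5 screened), HEPES pH 7.5, MgCl2 (0.1 mM), glycerol, dithiothreitol, 30 °C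
Reagents that add atoms: none
Why: Proposed new method: the enzyme protonates C3 of the terminal C3=C4 olefin of 3, C5 of the C5=C10 olefin attacks the C4 cation and C9 of the C8=C9 olefin attacks the resulting C10 cation, so that ring A closes by C4–C5 and ring B by C9–C10, each as a 6-endo-trig cation–olefin closure, leaving a tertiary cation at C8. In the chair–boat (syn) fold the C9 hydrogen and the C10 methyl lie on the same β face; the hydrogen moves from C9 to C8 and C20 from C10 to C9 in two stepwise suprafacial 1,2-shifts, and loss of the 5α-proton from the C10 cation gives the C5=C10 olefin. The closest known reaction type is the class 2 diterpene cyclase conversion of 3 into halimadienyl diphosphates by the same cyclisation, hydride shift and methyl shift; the combination of the syn fold with termination at C5 has not been shown and is to be reached by exchanging the catalytic-base histidine of a syn-copalyl diphosphate synthase and screening the residues near C5. C8 (8R, methyl α) is fixed by the face on which the hydride arrives, which is the face it occupied on C9, and C9 (9R, methyl β) by the face from which C20 leaves C10; both follow from the (E)-geometry of the C5=C10 and C8=C9 olefins of 3 and the boat fold of ring B, and the absolute sense comes from the chiral active site. The step needs selectivity against loss of a C17 proton, capture of water at C8 and a further C5-to-C10 hydride shift; the diphosphate anchor of 3, the missing base at C17 and the dry active site leave the two shifts as the only exit, and the tetrasubstituted olefin is the most stable end point.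

Step 4
Reactants: 4 syn-halima-5(10),13E-dien-15-yl diphosphate
Product: 5 syn-halima-5(10),13E-dien-15-ol (8R,9R)
Conditions: calf intestinal alkaline phosphatase, glycine buffer pH 9.5, MgCl2, ZnCl2, 37 °C (run on the crude solution of 4); hexane extraction
Reagents that add atoms: none
Why: Enzymatic phosphate ester hydrolysis by P–O cleavage; the C15–O bond is never ionised, so the allylic alcohol keeps its position and (E)-geometry.

Step 5
Reactants: 5 syn-halima-5(10),13E-dien-15-ol
Product: 6 (13S,14S)-13,14-epoxy-syn-halim-5(10)-en-15-ol
Conditions: Ti(OiPr)4 (10 mol %), L-(+)-diethyl tartrate (12 mol %), t-BuOOH, 4 Å MS, CH2Cl2, −20 °C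
Reagents that add atoms: tert-butyl hydroperoxide, CC(C)(C)OO
Why: Sharpless asymmetric epoxidation; only the olefin of the titanium-bound allylic alcohol reacts, so C5=C10 is spared. With the L-(+)-tartrate ligand an (E)-3-methylalk-2-en-1-ol gives the (2S,3S)-type epoxide, here 13S,14S, by reagent control, the ring stereocentres being too remote to interfere.

Step 6
Reactants: 6 (13S,14S)-13,14-epoxy-syn-halim-5(10)-en-15-ol
Product: 7 (13S,14R)-13,14-epoxy-15-iodo-syn-halim-5(10)-ene
Conditions: I2, PPh3, imidazole, CH2Cl2, 0 °C
Reagents that add atoms: iodine, II
Why: Appel-type iodination of the primary alcohol under buffered conditions that leave the epoxide closed; C13 and C14 are untouched (the C14 descriptor changes only because iodine raises the rank of C15).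

Step 7
Reactants: 7 (13S,14R)-13,14-epoxy-15-iodo-syn-halim-5(10)-ene
Product: 8 (13S)-syn-halima-5(10),14-dien-13-ol
Conditions: activated Zn dust, EtOH, reflux; aqueous NH4Cl
Reagents that add atoms: none
Why: Reductive elimination of a 2,3-epoxy iodide: zinc inserts into the C–I bond and β-elimination opens the oxirane at C14–O, giving the vinyl group and the tertiary alcohol; the C13–O bond is not broken, so 13S is retained.

Step 8
Reactants: 8 (13S)-syn-halima-5(10),14-dien-13-ol
Product: 10 (13S)-13-hydroxy-syn-halima-5(10),14-dien-6-one, via C6 tert-butyl peroxide 9 (not isolated)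
Conditions: Rh2(cap)4 (1 mol %; cap = caprolactamate), t-BuOOH (70% aq., 5 equiv), K2CO3, CH2Cl2, 25 °C, stopped short of full conversion
Reagents that add atoms: tert-butyl hydroperoxide, CC(C)(C)OO
Why: Allylic C–H oxidation by tert-butylperoxyl radicals: abstraction at C6 gives the C6–C5–C10 allyl radical, which is trapped at its secondary end as peroxide 9 and collapses to the enone. The vinyl carbinol has no allylic hydrogen and, without hexavalent chromium, cannot undergo oxidative 1,3-transposition. The C1 methylene is flanked by the more crowded C9 (chain, with the C8 methyl behind it), which should bias but not exclude reaction there, so the 1-oxo isomer is expected as a separable by-product.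

Step 9
Reactants: 10 (13S)-13-hydroxy-syn-halima-5(10),14-dien-6-one
Product: 12 (7R,13S)-7β,13-dihydroxy-syn-halima-5(10),14-dien-6-one, via dipotassium enolate 11 (not isolated)
Conditions: KN(SiMe3)2 (2.3 equiv), THF, −78 °C; 2-(phenylsulfonyl)-3-phenyloxaziridine, −78 °C; NH4Cl
Reagents that add atoms: 2-(phenylsulfonyl)-3-phenyloxaziridine (Davis oxaziridine), O=S(=O)(c1ccccc1)N1OC1c1ccccc1
Why: Kinetic α′-deprotonation of the enone at C7 (one equivalent of base is taken by the C13 hydroxyl) and Davis enolate hydroxylation; the oxidant approaches C7 anti to the adjacent 8α-methyl, giving the 7β-alcohol (7R).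

Step 10
Reactants: 12 (7R,13S)-7β,13-dihydroxy-syn-halima-5(10),14-dien-6-one
Product: 13 (7R,13S)-7β-acetoxy-13-hydroxy-syn-halima-5(10),14-dien-6-one
Conditions: Ac2O, pyridine, DMAP (cat.), CH2Cl2, 0 °C
Reagents that add atoms: acetic anhydride, CC(=O)OC(C)=O
Why: Acylation of the only secondary hydroxyl; the hindered tertiary C13 alcohol does not react under these mild conditions.

Step 11
Reactants: 13 (7R,13S)-7β-acetoxy-13-hydroxy-syn-halima-5(10),14-dien-6-one
Product: 14 (6S,7R,8S,9R,13S)-6β,13-dihydroxy-syn-halima-5(10),14-dien-7β-yl acetate (target)
Conditions: LiBH(s-Bu)3 (2.2 equiv), THF, −78 °C; AcOH, −78 °C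
Reagents that add atoms: none
Why: 1,2-Reduction of a β,β-disubstituted enone by a bulky trialkylborohydride; hydride enters from the α face, anti to the 7β-acetoxy group (Felkin–Anh) and along the equatorial trajectory, so the hydroxyl is 6β, cis to the acetate and pseudoaxial, where it avoids allylic strain with the C4 gem-dimethyl group. The cold acidic quench protonates the alkoxide before the acetate can shift.

## Compound list

1 | (2E,6E,10E)-geranylgeraniol | CC(C)=CCC/C(C)=C/CC/C(C)=C/CC/C(C)=C/CO | starting material
2 | (2E,6E,10E)-geranylgeranyl chloride | CC(C)=CCC/C(C)=C/CC/C(C)=C/CC/C(C)=C/CCl | intermediate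
3 | (2E,6E,10E)-geranylgeranyl diphosphate (free acid form) | CC(C)=CCC/C(C)=C/CC/C(C)=C/CC/C(C)=C/COP(=O)(O)OP(=O)(O)O | intermediate
4 | (8R,9R)-syn-halima-5(10),13E-dien-15-yl diphosphate (free acid form) | OP(=O)(O)OP(=O)(O)OC/C=C(\C)CC[C@@]1(C)C2=C(CC[C@H]1C)C(C)(C)CCC2 | intermediate
5 | (8R,9R)-syn-halima-5(10),13E-dien-15-ol | OC/C=C(\C)CC[C@@]1(C)C2=C(CC[C@H]1C)C(C)(C)CCC2 | intermediate
6 | (8R,9R,13S,14S)-13,14-epoxy-syn-halim-5(10)-en-15-ol | OC[C@@H]1O[C@@]1(C)CC[C@@]2(C)C3=C(CC[C@H]2C)C(C)(C)CCC3 | intermediate
7 | (8R,9R,13S,14R)-13,14-epoxy-15-iodo-syn-halim-5(10)-ene | IC[C@@H]1O[C@@]1(C)CC[C@@]2(C)C3=C(CC[C@H]2C)C(C)(C)CCC3 | intermediate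
8 | (8R,9R,13S)-syn-halima-5(10),14-dien-13-ol | C=C[C@@](C)(O)CC[C@@]1(C)C2=C(CC[C@H]1C)C(C)(C)CCC2 | intermediate
9 | (8R,9R,13S)-6-(tert-butylperoxy)-syn-halima-5(10),14-dien-13-ol (both C6 epimers) | C=C[C@@](C)(O)CC[C@@]1(C)C2=C(C(OOC(C)(C)C)C[C@H]1C)C(C)(C)CCC2 | intermediate (not isolated)
10 | (8R,9R,13S)-13-hydroxy-syn-halima-5(10),14-dien-6-one | C=C[C@@](C)(O)CC[C@@]1(C)C2=C(C(=O)C[C@H]1C)C(C)(C)CCC2 | intermediate
11 | dipotassium C13 alkoxide / C6–C7 enolate of 10 | C=C[C@@](C)([O-])CC[C@@]1(C)C2=C(C([O-])=C[C@H]1C)C(C)(C)CCC2.[K+].[K+] | intermediate (not isolated)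
12 | (7R,8S,9R,13S)-7β,13-dihydroxy-syn-halima-5(10),14-dien-6-one | C=C[C@@](C)(O)CC[C@@]1(C)C2=C(C(=O)[C@H](O)[C@H]1C)C(C)(C)CCC2 | intermediate
13 | (7R,8S,9R,13S)-7β-acetoxy-13-hydroxy-syn-halima-5(10),14-dien-6-one | C=C[C@@](C)(O)CC[C@@]1(C)C2=C(C(=O)[C@H](OC(C)=O)[C@H]1C)C(C)(C)CCC2 | intermediate
14 | (6S,7R,8S,9R,13S)-6β,13-dihydroxy-syn-halima-5(10),14-dien-7β-yl acetate | C=C[C@@](C)(O)CC[C@@]1(C)C2=C([C@H](O)[C@H](OC(C)=O)[C@H]1C)C(C)(C)CCC2 | target

## Step count and risks

Total: 11 steps. Longest linear sequence: 11 steps (one line from 1 to 14).

**Step 3 (key step, proposed new method).** The cascade may end at the wrong stage. The C8 cation can lose a C17 proton (the outcome of the parent enzyme) or take up water, or after both shifts a further C5-to-C10 hydride shift and loss of a C6 proton can occur, because the variant must move both the base and bound water relative to the migrating charge. Fallback with known chemistry, from 3 back to 5: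
- The unmodified syn-copalyl diphosphate synthase, a known conversion of 3, gives syn-copalyl diphosphate F1.
- Alkaline phosphatase gives syn-copalol F2.
- MnO2 gives syn-copalal F3, whose chain olefin, as an enal, is no longer a π-nucleophile.
- BF3·OEt2 in CH2Cl2 at −50 to −10 °C protonates the exocyclic C8=C17 olefin. The C8 cation undergoes the same 9β-hydride and 10β-methyl shifts and loses the C5 proton, the acid-promoted friedo rearrangement known for C8 cations of drimane and labdane frameworks, to give syn-halima-5(10),13E-dien-15-al F4.
- NaBH4 with CeCl3·7H2O in MeOH returns 5.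

**Step 8.** The oxidation may not distinguish the two allylic methylenes, since C1 and C6 differ only in the more remote substituents, and the enone can be oxidised further at C1. Fallback that fixes the site through the chain, from 8 back to 10:
- PhSeCl at −78 °C induces 6-exo attack of the C13 hydroxyl on C10 from the α face, giving (13S)-10α,13-epoxy-5β-(phenylselanyl)-syn-halim-14-ene F5.
- H2O2 with pyridine gives the selenoxide, which can eliminate only toward C6, to (13S)-10α,13-epoxy-syn-halima-5,14-diene F6.
- mCPBA with NaHCO3 epoxidises the trisubstituted olefin in preference to the vinyl group, giving the 5β,6β-epoxide F7 (either face serves).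
- Cp2TiCl (trivalent titanium, from Cp2TiCl2 and Mn) with 1,4-cyclohexadiene opens the oxirane to the tertiary C5 radical and reduces it, giving (13S)-10α,13-epoxy-syn-halim-14-en-6β-ol F8.
- Dess–Martin periodinane gives the ketone F9.
- DBU expels the C10 alkoxide by E1cB elimination and gives 10.

**Step 11.** Hydride transfer to the hindered ketone may be slow, leaving time for reduction of the acetate or for an O7-to-O6 acyl shift in the alkoxide, and some attack from the β face is possible. Fallback that reverses the order, from 12 to 14: LiBH(s-Bu)3 at −78 °C reduces the free ketol to (6S,7R,13S)-syn-halima-5(10),14-diene-6β,7β,13-triol F10. Ac2O in pyridine at −20 °C without DMAP then acylates the equatorial C7 hydroxyl in preference to the pseudoaxial, doubly flanked C6 hydroxyl and the tertiary C13 hydroxyl, giving 14.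

**Step 9.** Deprotonation may occur at C1 (the γ position, giving the extended dienolate), or the oxidant may enter cis to the C8 methyl. Fallback from 10 directly to 13: α′-acetoxylation with Mn(OAc)3·2H2O in refluxing benzene, a radical ligand-transfer process in which the acetate should settle trans to the C8 methyl in the equatorial position. No new compound is involved.

## Further compounds

F1 | step 3 | syn-copalyl diphosphate (9β-H, 10β-methyl; free acid form) | OP(=O)(O)OP(=O)(O)OC/C=C(\C)CC[C@@H]1C(=C)CC[C@H]2C(C)(C)CCC[C@]12C
F2 | step 3 | syn-copalol (syn-labda-8(17),13E-dien-15-ol) | OC/C=C(\C)CC[C@@H]1C(=C)CC[C@H]2C(C)(C)CCC[C@]12C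
F3 | step 3 | syn-copalal (syn-labda-8(17),13E-dien-15-al) | O=C/C=C(\C)CC[C@@H]1C(=C)CC[C@H]2C(C)(C)CCC[C@]12C
F4 | step 3 | syn-halima-5(10),13E-dien-15-al | O=C/C=C(\C)CC[C@@]1(C)C2=C(CC[C@H]1C)C(C)(C)CCC2
F5 | step 8 | (13S)-10α,13-epoxy-5β-(phenylselanyl)-syn-halim-14-ene | C=C[C@]1(C)CC[C@]2(C)[C@H](C)CC[C@]3([Se]c4ccccc4)C(C)(C)CCC[C@@]23O1
F6 | step 8 | (13S)-10α,13-epoxy-syn-halima-5,14-diene | C=C[C@]1(C)CC[C@]2(C)[C@H](C)CC=C3C(C)(C)CCC[C@@]23O1
F7 | step 8 | (13S)-5β,6β:10α,13-diepoxy-syn-halim-14-ene | C=C[C@]1(C)CC[C@]2(C)[C@H](C)C[C@H]3O[C@@]43C(C)(C)CCC[C@@]24O1
F8 | step 8 | (13S)-10α,13-epoxy-5α-H-syn-halim-14-en-6β-ol | C=C[C@]1(C)CC[C@]2(C)[C@H](C)C[C@@H](O)[C@H]3C(C)(C)CCC[C@@]23O1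
F9 | step 8 | (13S)-10α,13-epoxy-5α-H-syn-halim-14-en-6-one | C=C[C@]1(C)CC[C@]2(C)[C@H](C)CC(=O)[C@H]3C(C)(C)CCC[C@@]23O1
F10 | step 11 | (6S,7R,8S,9R,13S)-syn-halima-5(10),14-diene-6β,7β,13-triol | C=C[C@@](C)(O)CC[C@@]1(C)C2=C([C@H](O)[C@H](O)[C@H]1C)C(C)(C)CCC2
F0 | step 9 | none | none
A1 | alternative 1 | 2-(2,5,5-trimethyl-5,6,7,8-tetrahydronaphthalen-1-yl)ethanol | OCCc1c(C)ccc2c1CCCC2(C)C
A2 | alternative 1 | 2-[(3R,4S)-3,4-dihydroxy-2,5,5-trimethyl-3,4,5,6,7,8-hexahydronaphthalen-1-yl]ethanol (6S,7R in halimane numbering) | OCCC1=C(C)[C@@H](O)[C@@H](O)C2=C1CCCC2(C)C
A3 | alternative 2 | (3R,4R)-4-(3,3-dimethylcyclohex-1-en-1-yl)-3,4-dimethyl-5-(pivaloyloxy)pentanoyl chloride | O=C(Cl)C[C@@H](C)[C@@](C)(COC(=O)C(C)(C)C)C1=CC(C)(C)CCC1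
A4 | alternative 2 | [(1R,2R)-1,2,5,5-tetramethyl-4-oxo-1,2,3,4,5,6,7,8-octahydronaphthalen-1-yl]methyl pivalate | CC(C)(C)C(=O)OC[C@@]1(C)C2=C(C(=O)C[C@H]1C)C(C)(C)CCC2
A5 | alternative 3 | (1S)-4,8,8-trimethyl-1-[(E)-prop-1-enyl]-1,4,5,6,7,8-hexahydro-3H-isochromen-3-one (C4 epimers) | C/C=C/[C@@H]1OC(=O)C(C)C2=C1C(C)(C)CCC2
A6 | alternative 3 | trimethylsilyl ketene acetal of A5 | C/C=C/[C@@H]1OC(O[Si](C)(C)C)=C(C)C2=C1C(C)(C)CCC2
A7 | alternative 3 | (1R,2R)-1,2,5,5-tetramethyl-1,2,5,6,7,8-hexahydronaphthalene-1-carboxylic acid | OC(=O)[C@@]1(C)C2=C(C=C[C@H]1C)C(C)(C)CCC2
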